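**Plan**

1. Labdane numbering is used (C19 = lactone C=O on C4, C20 = lactone CH2 on C10; α/β as in the usual labdane drawing with C20 β). The retrosynthesis cuts O–C15 of the enol ether, the 8,17-epoxide, C9–O of the spiro ether and C9–C11, then C1–C10, C4–C3, and the aryl/lactone bonds C4–C5 and C10–C20.
2. Enabling feature: ring A (C1–C5, C10) and the bridge C19–O–C20 form a 3-oxabicyclo[3.3.1]nonan-2-one that shares C4, C5 and C10 with ring B. Ring B can therefore be carried as the arene of an isochroman-3-one, and C10 made quaternary by C-alkylation ortho to a C9 phenoxide.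
3. Forward order: 4-methoxy-2-methylphenol → lactone ring (isochromanone) → quaternary C4 → ring A by dearomatisation → C11–C16 chain added at C9 → ring B adjusted → spiro-tetrahydrofuran → 8,17-epoxide → dihydrofuran last.
4. Stereochemistry: C4 from an asymmetric phase-transfer alkylation; C10 relayed from C4 through the lactone; C5 by equilibration to the trans ring fusion; C6 by α-face hydride attack; C9 by ring closure anti to axial C20; C8 by 6β-hydroxyl-directed epoxidation; C13 from a Sharpless asymmetric epoxidation in the side chain.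

Key step: step 9

Remark: conjugate bases that form and react under one set of conditions (phenoxides, enolates) and species that only await aqueous work-up are treated as forms of the numbered compound; organometallic or covalent species that persist until a second reagent is added are numbered as intermediates.

**Core: steps 1–9**

Step 1
Reactants: 1 4-methoxy-2-methylphenol; 2 formaldehyde
Product: 3 2-(hydroxymethyl)-4-methoxy-6-methylphenol
Conditions: 37% aqueous CH2O, NaOH (1 equiv), H2O, 25 °C; then dilute HCl to pH 6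
Reagents that add atoms: none
Why: Lederer–Manasse hydroxymethylation of the phenoxide, in which the para position carries OMe and one ortho position the methyl group, so only the remaining ortho carbon (future C10) can react.

Step 2
Reactants: 3 2-(hydroxymethyl)-4-methoxy-6-methylphenol
Product: 4 (2-isopropoxy-5-methoxy-3-methylphenyl)methanol
Conditions: 2-bromopropane, K2CO3, DMF, 60 °C
Reagents that add atoms: 2-bromopropane, CC(C)Br
Why: Williamson etherification in which only the phenol is deprotonated by carbonate, so the benzylic alcohol stays free.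

Step 3
Reactants: 4 (2-isopropoxy-5-methoxy-3-methylphenyl)methanol
Product: 6 (2-bromo-6-isopropoxy-3-methoxy-5-methylphenyl)methanol, via dilithio arene 5 (not isolated)
Conditions: n-BuLi (2.4 equiv), TMEDA, Et2O, 0 → 25 °C; then BrCCl2CCl2Br, −78 °C
Reagents that add atoms: 1,2-dibromotetrachloroethane, BrC(Cl)(Cl)C(Cl)(Cl)Br
Why: directed ortho-metalation in which the lithium benzyl alkoxide and the meta-related methoxy group cooperate to lithiate the CH between them (future C5), followed by bromine transfer to the aryllithium.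

Step 4
Reactants: 6 (2-bromo-6-isopropoxy-3-methoxy-5-methylphenyl)methanol; 7 tert-butyl propanoate
Product: 8 tert-butyl 2-[2-(hydroxymethyl)-3-isopropoxy-6-methoxy-4-methylphenyl]propanoate (racemic)
Conditions: LiN(SiMe3)2 (3.3 equiv), Pd(dba)2 (5 mol %), P(t-Bu)3 (5 mol %), toluene, 25 → 50 °C
Reagents that add atoms: none
Why: palladium-catalysed α-arylation of the ester enolate (zerovalent palladium with a bulky electron-rich phosphine for the di-ortho-substituted bromide), with extra base to cover the free hydroxyl and the more acidic product.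

Step 5
Reactants: 8 tert-butyl 2-[2-(hydroxymethyl)-3-isopropoxy-6-methoxy-4-methylphenyl]propanoate
Product: 10 8-isopropoxy-5-methoxy-4,7-dimethylisochroman-3-one (racemic), via hydroxy acid 9 (not isolated)
Conditions: CF3CO2H, CH2Cl2, 0 → 25 °C
Reagents that add atoms: none
Why: acidolysis of the tert-butyl ester followed by acid-catalysed lactonisation with the electron-rich ortho-hydroxymethyl group to the six-membered lactone.

Step 6
Reactants: 10 8-isopropoxy-5-methoxy-4,7-dimethylisochroman-3-one; 11 1-bromo-3-chloropropane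
Product: 12 (S)-4-(3-chloropropyl)-8-isopropoxy-5-methoxy-4,7-dimethylisochroman-3-one
Conditions: 11 (3 equiv), N-(9-anthracenylmethyl)-O-allylcinchonidinium or -cinchoninium bromide (10 mol %, pseudo-enantiomer chosen for 4S), solid CsOH·H2O, toluene/CH2Cl2, −40 °C
Reagents that add atoms: none
Why: asymmetric phase-transfer alkylation of the benzylic lactone enolate (the oxa analogue of the 1-methyl-2-tetralone enolates used in this reaction type), in which the chiral ammonium cation shields one enolate face so that the bromide end of the electrophile sets C4 as S; the pseudo-enantiomer that leads to 12 would be identified by a test reaction.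

Step 7
Reactants: 12 (S)-4-(3-chloropropyl)-8-isopropoxy-5-methoxy-4,7-dimethylisochroman-3-one
Product: 13 (S)-4-(3-chloropropyl)-8-hydroxy-5-methoxy-4,7-dimethylisochroman-3-one
Conditions: BCl3 (1 M in CH2Cl2), CH2Cl2, −78 → −20 °C; aqueous NaHCO3 work-up
Reagents that add atoms: none
Why: Lewis-acid dealkylation that cleaves the twisted, di-ortho-substituted isopropyl aryl ether through a secondary alkyl chloride, while the methyl ether, lactone and alkyl chloride survive at low temperature.

Step 8
Reactants: 13 (S)-4-(3-chloropropyl)-8-hydroxy-5-methoxy-4,7-dimethylisochroman-3-one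
Product: 14 (S)-8-hydroxy-4-(3-iodopropyl)-5-methoxy-4,7-dimethylisochroman-3-one
Conditions: NaI, acetone, reflux
Reagents that add atoms: sodium iodide, [Na+].[I-]
Why: Finkelstein exchange driven by precipitation of NaCl under neutral conditions that leave the phenol unalkylated.

Step 9
Reactants: 14 (S)-8-hydroxy-4-(3-iodopropyl)-5-methoxy-4,7-dimethylisochroman-3-one
Product: 15 (4S,10S)-6-methoxy-9-oxo-11,12,13,14,15,16-hexanorlabda-5,7-dien-19,20-olide
Conditions: KOt-Bu (1.0 equiv), t-BuOH/THF, about 0.005 M, 25 → 60 °C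
Reagents that add atoms: none
Why: The potassium phenoxide of 14 is ambident and displaces iodide at C1 through its ortho carbon C10 in an SN2 reaction, which turns the arene into a 6,6-disubstituted cyclohexa-2,4-dienone that keeps the C6 enol ether. The closest known reaction type is the intramolecular alkylative dearomatisation of phenoxides in its ortho (Ar2-6) mode. Ring A (C10, C5, C4, C3, C2, C1) closes 6-exo-tet, the C4 chain standing out of the arene plane because C4 is sp3 within the lactone. C10 is the only new stereocentre and is fixed by C4, because the lactone bridge and the new carbon bridge must span the same two bridgeheads and only the isomer with C19 and C20 cis can form. The step needs C- over O-alkylation at one ring carbon: O-alkylation would require an eight-membered ring, C6 and C8 are out of reach, high dilution suppresses intermolecular O-alkylation and tert-butanol hydrogen-bonds the phenoxide oxygen. One equivalent of base is used because alkoxide opening of the lactone in the product would trigger retro-aldol loss of C20, and any reversible opening of the ortho-hydroxybenzyl ester to a quinone methide is repaired by reclosure of the tethered carboxylate.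

**Side chain: steps 10–17**

Step 10
Reactants: 16 but-2-yne-1,4-diol
Product: 17 4-[(triisopropylsilyl)oxy]but-2-yn-1-ol
Conditions: NaH (1.0 equiv), THF, 25 °C; then i-Pr3SiCl
Reagents that add atoms: chlorotriisopropylsilane, CC(C)[Si](Cl)(C(C)C)C(C)C
Why: monosilylation of a symmetric diol through its sparingly soluble monosodium alkoxide, which suppresses double silylation.

Step 11
Reactants: 17 4-[(triisopropylsilyl)oxy]but-2-yn-1-ol
Product: 19 (Z)-3-iodo-4-[(triisopropylsilyl)oxy]but-2-en-1-ol, via cyclic alkenylalanate 18 (not isolated)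
Conditions: NaAlH2(OCH2CH2OMe)2, THF, 0 °C; then I2, −78 °C
Reagents that add atoms: iodine, II
Why: hydroxyl-directed trans-hydroalumination of the propargylic alcohol places aluminium on C3 in a five-membered alanate, and iodinolysis with retention gives the (Z)-3-iodo allylic alcohol.

Step 12
Reactants: 19 (Z)-3-iodo-4-[(triisopropylsilyl)oxy]but-2-en-1-ol; 20 ethynyltriisopropylsilane
Product: 21 (E)-4-[(triisopropylsilyl)oxy]-3-[(triisopropylsilyl)ethynyl]but-2-en-1-ol
Conditions: PdCl2(PPh3)2 (3 mol %), CuI (5 mol %), Et3N, THF, 25 °C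
Reagents that add atoms: none
Why: Sonogashira coupling of the alkenyl iodide with the terminal alkyne, with retention of alkene geometry (CH2OH cis to the alkynyl group).

Step 13
Reactants: 21 (E)-4-[(triisopropylsilyl)oxy]-3-[(triisopropylsilyl)ethynyl]but-2-en-1-ol
Product: 22 [(2R,3R)-3-{[(triisopropylsilyl)oxy]methyl}-3-[(triisopropylsilyl)ethynyl]oxiran-2-yl]methanol
Conditions: Ti(Oi-Pr)4 (10 mol %), D-(−)-diethyl tartrate (12 mol %), t-BuOOH, 4 Å molecular sieves, CH2Cl2, −20 °C
Reagents that add atoms: tert-butyl hydroperoxide, CC(C)(C)OO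
Why: Sharpless asymmetric epoxidation of a 3,3-disubstituted allylic alcohol, where the D-(−)-tartrate should deliver oxygen to the face that gives the (2R,3R)-epoxide (same substitution pattern and sense as geraniol, mirror tartrate), which fixes the later C13 centre.

Step 14
Reactants: 22 [(2R,3R)-3-{[(triisopropylsilyl)oxy]methyl}-3-[(triisopropylsilyl)ethynyl]oxiran-2-yl]methanol
Product: 23 (2S,3R)-2-(iodomethyl)-3-{[(triisopropylsilyl)oxy]methyl}-3-[(triisopropylsilyl)ethynyl]oxirane
Conditions: PPh3, I2, imidazole, THF, 0 °C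
Reagents that add atoms: iodine, II
Why: Appel-type iodination of the primary alcohol under conditions that leave the epoxide intact (the descriptor at C2 changes only because of CIP priority).

Step 15
Reactants: 23 (2S,3R)-2-(iodomethyl)-3-{[(triisopropylsilyl)oxy]methyl}-3-[(triisopropylsilyl)ethynyl]oxirane
Product: 24 (R)-1-[(triisopropylsilyl)oxy]-2-[(triisopropylsilyl)ethynyl]but-3-en-2-ol
Conditions: Zn dust, EtOH, 60 °C
Reagents that add atoms: none
Why: zinc-mediated reductive β-elimination of the 2,3-epoxy iodide, which opens the epoxide toward the metal and gives the tertiary allylic alcohol without breaking the C–O bond at the stereocentre.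

Step 16
Reactants: 24 (R)-1-[(triisopropylsilyl)oxy]-2-[(triisopropylsilyl)ethynyl]but-3-en-2-ol
Product: 26 (R)-4-[(triisopropylsilyl)oxy]-3-[(triisopropylsilyl)ethynyl]butane-1,3-diol, via B-alkyl borane 25 (not isolated)
Conditions: 9-borabicyclo[3.3.1]nonane (9-BBN-H), THF, 0 → 25 °C; then NaOH, H2O2, 0 °C
Reagents that add atoms: hydrogen peroxide, OO
Why: anti-Markovnikov hydroboration of the monosubstituted alkene (the hindered silylalkyne is not touched) followed by oxidation of the C–B bond with retention.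

Step 17
Reactants: 26 (R)-4-[(triisopropylsilyl)oxy]-3-[(triisopropylsilyl)ethynyl]butane-1,3-diol
Product: 27 (R)-4-iodo-1-[(triisopropylsilyl)oxy]-2-[(triisopropylsilyl)ethynyl]butan-2-ol
Conditions: PPh3, I2, imidazole, CH2Cl2, 0 °C
Reagents that add atoms: iodine, II
Why: Appel-type iodination that is selective for the primary hydroxyl and kept neutral so that the γ-iodo alcohol does not close to an oxetane.

**Union and endgame: steps 18–25**

Step 18
Reactants: 15 (4S,10S)-6-methoxy-9-oxo-11,12,13,14,15,16-hexanorlabda-5,7-dien-19,20-olide; 27 (R)-4-iodo-1-[(triisopropylsilyl)oxy]-2-[(triisopropylsilyl)ethynyl]butan-2-ol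
Product: 31 (13R)-9,13-dihydroxy-6-oxo-16-(triisopropylsilyloxy)-15-(triisopropylsilyl)-5α-labd-7-en-14-yn-19,20-olide (C9 epimers), via dilithio side chain 28 (not isolated), via organocerium reagent 29 (not isolated), via C9 carbinol 30 (not isolated)
Conditions: 27 (1.5 equiv), MeLi then t-BuLi (2 equiv per iodide), Et2O, −78 °C; CeCl3, THF, −78 °C; then 15, −78 °C; aqueous NH4Cl; then oxalic acid, THF/H2O, 0 → 25 °C
Reagents that add atoms: water, O
Why: iodine–lithium exchange on the lithium alkoxide of 27 gives a γ-oxido alkyllithium that is transmetalated to the less basic organocerium reagent and adds 1,2 to the hindered C9 ketone (both C9 epimers are expected and both are used, since C9 is reset in step 21), after which mild acid protonates the dienol ether at C5 and hydrolysis gives the 7-en-6-one, C5 being free to equilibrate to the trans-fused 5α-H isomer in which C6 is equatorial on ring A.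

Step 19
Reactants: 31 (13R)-9,13-dihydroxy-6-oxo-16-(triisopropylsilyloxy)-15-(triisopropylsilyl)-5α-labd-7-en-14-yn-19,20-olide
Product: 33 (13R)-9,13-dihydroxy-6-oxo-16-(triisopropylsilyloxy)-15-(triisopropylsilyl)-5α-labd-8(17)-en-14-yn-19,20-olide (C9 epimers), via tripotassium dienolate 32 (not isolated)
Conditions: KOt-Bu (5 equiv), t-BuOH/THF, 0 → 25 °C; inverse quench into AcOH/THF, −78 °C
Reagents that add atoms: none
Why: base-mediated deconjugation in which the extended dienolate is formed by γ-deprotonation of the C17 methyl group (C9 has no hydrogen) and kinetic protonation at the α-carbon C7 gives the β,γ-unsaturated ketone with the exocyclic alkene.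

Step 20
Reactants: 33 (13R)-9,13-dihydroxy-6-oxo-16-(triisopropylsilyloxy)-15-(triisopropylsilyl)-5α-labd-8(17)-en-14-yn-19,20-olide
Product: 34 (13R)-6β,9,13-trihydroxy-16-(triisopropylsilyloxy)-15-(triisopropylsilyl)-5α-labd-8(17)-en-14-yn-19,20-olide (C9 epimers)
Conditions: NaBH4, CeCl3·7H2O, MeOH, −40 °C; product used at once
Reagents that add atoms: none
Why: Luche reduction under nearly neutral conditions that do not reconjugate the enone, in which the β face of the C6 carbonyl is screened by axial C20 and by C19 so that hydride adds from the α face and gives the axial 6β-alcohol.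

Step 21
Reactants: 34 (13R)-6β,9,13-trihydroxy-16-(triisopropylsilyloxy)-15-(triisopropylsilyl)-5α-labd-8(17)-en-14-yn-19,20-olide
Product: 35 (13R)-9α,13-epoxy-6β-hydroxy-16-(triisopropylsilyloxy)-15-(triisopropylsilyl)-5α-labd-8(17)-en-14-yn-19,20-olide
Conditions: (+)-camphor-10-sulfonic acid (10 mol %), 4 Å molecular sieves, CH2Cl2, −20 → 0 °C; Et3N quench
Reagents that add atoms: none
Why: acid-catalysed dehydrative etherification in which the tertiary allylic C9 hydroxyl of either epimer ionises to the same C9–C8–C17 allyl cation and the tertiary C13 hydroxyl captures it at C9 in a five-membered ring closure from the α face, anti to the axial C20 on the neighbouring quaternary C10, so that the new C–O bond is 9α and C11 is β, while C13 is not touched.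

Step 22
Reactants: 35 (13R)-9α,13-epoxy-6β-hydroxy-16-(triisopropylsilyloxy)-15-(triisopropylsilyl)-5α-labd-8(17)-en-14-yn-19,20-olide
Product: 36 (13R)-8β,17:9α,13-diepoxy-6β-hydroxy-16-(triisopropylsilyloxy)-15-(triisopropylsilyl)-5α-labd-14-yn-19,20-olide
Conditions: VO(acac)2 (5 mol %), t-BuOOH (decane solution), CH2Cl2, 0 → 25 °C
Reagents that add atoms: tert-butyl hydroperoxide, CC(C)(C)OO
Why: vanadium-catalysed hydroxyl-directed epoxidation in which the axial homoallylic 6β-hydroxyl binds the metal peroxide and delivers oxygen to the β face of the 8(17)-alkene, against the steric preference for α attack, to give the 8β,17-epoxide.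

Step 23
Reactants: 36 (13R)-8β,17:9α,13-diepoxy-6β-hydroxy-16-(triisopropylsilyloxy)-15-(triisopropylsilyl)-5α-labd-14-yn-19,20-olide
Product: 37 (13R)-6β-acetoxy-8β,17:9α,13-diepoxy-16-(triisopropylsilyloxy)-15-(triisopropylsilyl)-5α-labd-14-yn-19,20-olide
Conditions: Ac2O, DMAP, Et3N, CH2Cl2, 25 °C
Reagents that add atoms: acetic anhydride, CC(=O)OC(C)=O
Why: DMAP-catalysed acylation of the hindered axial secondary alcohol, the only free hydroxyl in the molecule.

Step 24
Reactants: 37 (13R)-6β-acetoxy-8β,17:9α,13-diepoxy-16-(triisopropylsilyloxy)-15-(triisopropylsilyl)-5α-labd-14-yn-19,20-olide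
Product: 38 (13R)-6β-acetoxy-8β,17:9α,13-diepoxy-16-hydroxy-5α-labd-14-yn-19,20-olide
Conditions: Bu4NF, AcOH (1:1), THF, 25 → 40 °C
Reagents that add atoms: none
Why: fluoride-induced cleavage of the Si–O and Si–C(sp) bonds in one operation, buffered by acetic acid so that acetate, lactone and epoxide survive.

Step 25
Reactants: 38 (13R)-6β-acetoxy-8β,17:9α,13-diepoxy-16-hydroxy-5α-labd-14-yn-19,20-olide
Product: 39 (13R)-6β-acetoxy-8β,17:9α,13:15,16-triepoxy-5α-labd-14-en-19,20-olide (CNP0173713.2)
Conditions: Mo(CO)6 (30 mol %), Et3N, Et2O, hν (350 nm), 25 °C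
Reagents that add atoms: none
Why: alkynol cycloisomerisation in which the terminal alkyne becomes a molybdenum vinylidene whose electrophilic carbon C15 is attacked by the C16 hydroxyl in the endo mode, and protodemetalation gives the 2,3-dihydrofuran without forming a stereocentre, in a basic medium that spares the acid-labile spiro enol ether.

**Compound list**

1 | 4-methoxy-2-methylphenol | Cc1cc(OC)ccc1O | starting material
2 | formaldehyde | C=O | starting material
3 | 2-(hydroxymethyl)-4-methoxy-6-methylphenol | OCc1cc(OC)cc(C)c1O | intermediate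
4 | (2-isopropoxy-5-methoxy-3-methylphenyl)methanol | OCc1cc(OC)cc(C)c1OC(C)C | intermediate
5 | lithium (2-isopropoxy-6-lithio-5-methoxy-3-methylphenyl)methoxide | [Li]OCc1c([Li])c(OC)cc(C)c1OC(C)C | intermediate
6 | (2-bromo-6-isopropoxy-3-methoxy-5-methylphenyl)methanol | OCc1c(Br)c(OC)cc(C)c1OC(C)C | intermediate
7 | tert-butyl propanoate | CCC(=O)OC(C)(C)C | starting material
8 | tert-butyl 2-[2-(hydroxymethyl)-3-isopropoxy-6-methoxy-4-methylphenyl]propanoate (racemic) | CC(C(=O)OC(C)(C)C)c1c(CO)c(OC(C)C)c(C)cc1OC | intermediate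
9 | 2-[2-(hydroxymethyl)-3-isopropoxy-6-methoxy-4-methylphenyl]propanoic acid (racemic) | CC(C(O)=O)c1c(CO)c(OC(C)C)c(C)cc1OC | intermediate
10 | 8-isopropoxy-5-methoxy-4,7-dimethylisochroman-3-one (racemic) | CC1C(=O)OCc2c(OC(C)C)c(C)cc(OC)c12 | intermediate
11 | 1-bromo-3-chloropropane | ClCCCBr | starting material
12 | (S)-4-(3-chloropropyl)-8-isopropoxy-5-methoxy-4,7-dimethylisochroman-3-one | Cc1cc(OC)c2c(c1OC(C)C)COC(=O)[C@@]2(C)CCCCl | intermediate
13 | (S)-4-(3-chloropropyl)-8-hydroxy-5-methoxy-4,7-dimethylisochroman-3-one | Cc1cc(OC)c2c(c1O)COC(=O)[C@@]2(C)CCCCl | intermediate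
14 | (S)-8-hydroxy-4-(3-iodopropyl)-5-methoxy-4,7-dimethylisochroman-3-one | Cc1cc(OC)c2c(c1O)COC(=O)[C@@]2(C)CCCI | intermediate
15 | (4S,10S)-6-methoxy-9-oxo-11,12,13,14,15,16-hexanorlabda-5,7-dien-19,20-olide (bridged-lactone 2,4-cyclohexadienone) | O=C1C(C)=CC(OC)=C2[C@@](C)(C(=O)OC3)CCC[C@]123 | intermediate
16 | but-2-yne-1,4-diol | OCC#CCO | starting material
17 | 4-[(triisopropylsilyl)oxy]but-2-yn-1-ol | CC(C)[Si](OCC#CCO)(C(C)C)C(C)C | intermediate
18 | sodium cyclic alkenylalanate (2,5-dihydro-1,2-oxaluminole ate complex with aluminium on C3) | [Na+].COCCO[Al-]1(OCCOC)OCC=C1CO[Si](C(C)C)(C(C)C)C(C)C | intermediate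
19 | (Z)-3-iodo-4-[(triisopropylsilyl)oxy]but-2-en-1-ol | OC/C=C(\I)CO[Si](C(C)C)(C(C)C)C(C)C | intermediate
20 | ethynyltriisopropylsilane | C#C[Si](C(C)C)(C(C)C)C(C)C | starting material
21 | (E)-4-[(triisopropylsilyl)oxy]-3-[(triisopropylsilyl)ethynyl]but-2-en-1-ol | OC/C=C(\C#C[Si](C(C)C)(C(C)C)C(C)C)CO[Si](C(C)C)(C(C)C)C(C)C | intermediate
22 | [(2R,3R)-3-{[(triisopropylsilyl)oxy]methyl}-3-[(triisopropylsilyl)ethynyl]oxiran-2-yl]methanol | OC[C@H]1O[C@]1(C#C[Si](C(C)C)(C(C)C)C(C)C)CO[Si](C(C)C)(C(C)C)C(C)C | intermediate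
23 | (2S,3R)-2-(iodomethyl)-3-{[(triisopropylsilyl)oxy]methyl}-3-[(triisopropylsilyl)ethynyl]oxirane | IC[C@H]1O[C@]1(C#C[Si](C(C)C)(C(C)C)C(C)C)CO[Si](C(C)C)(C(C)C)C(C)C | intermediate
24 | (R)-1-[(triisopropylsilyl)oxy]-2-[(triisopropylsilyl)ethynyl]but-3-en-2-ol | C=C[C@@](O)(C#C[Si](C(C)C)(C(C)C)C(C)C)CO[Si](C(C)C)(C(C)C)C(C)C | intermediate
25 | B-alkyl-9-borabicyclo[3.3.1]nonane from 24 (boron on the terminal carbon) | C1CC2CCCC(C1)B2CC[C@@](O)(C#C[Si](C(C)C)(C(C)C)C(C)C)CO[Si](C(C)C)(C(C)C)C(C)C | intermediate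
26 | (R)-4-[(triisopropylsilyl)oxy]-3-[(triisopropylsilyl)ethynyl]butane-1,3-diol | OCC[C@@](O)(C#C[Si](C(C)C)(C(C)C)C(C)C)CO[Si](C(C)C)(C(C)C)C(C)C | intermediate
27 | (R)-4-iodo-1-[(triisopropylsilyl)oxy]-2-[(triisopropylsilyl)ethynyl]butan-2-ol | ICC[C@@](O)(C#C[Si](C(C)C)(C(C)C)C(C)C)CO[Si](C(C)C)(C(C)C)C(C)C | intermediate
28 | dilithio derivative of 27 (lithium alkoxide; lithium in place of iodine) | [Li]CC[C@@](O[Li])(C#C[Si](C(C)C)(C(C)C)C(C)C)CO[Si](C(C)C)(C(C)C)C(C)C | intermediate
29 | dichlorocerium alkyl from 28 (lithium alkoxide kept) | Cl[Ce](Cl)CC[C@@](O[Li])(C#C[Si](C(C)C)(C(C)C)C(C)C)CO[Si](C(C)C)(C(C)C)C(C)C | intermediate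
30 | (13R)-9,13-dihydroxy-6-methoxy-16-(triisopropylsilyloxy)-15-(triisopropylsilyl)labda-5,7-dien-14-yn-19,20-olide (C9 epimers) | OC1(CC[C@@](O)(C#C[Si](C(C)C)(C(C)C)C(C)C)CO[Si](C(C)C)(C(C)C)C(C)C)C(C)=CC(OC)=C2[C@@](C)(C(=O)OC3)CCC[C@]123 | intermediate
31 | (13R)-9,13-dihydroxy-6-oxo-16-(triisopropylsilyloxy)-15-(triisopropylsilyl)-5α-labd-7-en-14-yn-19,20-olide (C9 epimers) | O=C1C=C(C)C(O)(CC[C@@](O)(C#C[Si](C(C)C)(C(C)C)C(C)C)CO[Si](C(C)C)(C(C)C)C(C)C)[C@]23CCC[C@](C)(C(=O)OC2)[C@H]13 | intermediate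
32 | tripotassium 6-enolate-9,13-dialkoxide of the 6,8(17)-diene (extended dienolate of 31) | [K]OC1=CC(=C)C(O[K])(CC[C@@](O[K])(C#C[Si](C(C)C)(C(C)C)C(C)C)CO[Si](C(C)C)(C(C)C)C(C)C)[C@]23CCC[C@](C)(C(=O)OC2)[C@H]13 | intermediate
33 | (13R)-9,13-dihydroxy-6-oxo-16-(triisopropylsilyloxy)-15-(triisopropylsilyl)-5α-labd-8(17)-en-14-yn-19,20-olide (C9 epimers) | O=C1CC(=C)C(O)(CC[C@@](O)(C#C[Si](C(C)C)(C(C)C)C(C)C)CO[Si](C(C)C)(C(C)C)C(C)C)[C@]23CCC[C@](C)(C(=O)OC2)[C@H]13 | intermediate
34 | (13R)-6β,9,13-trihydroxy-16-(triisopropylsilyloxy)-15-(triisopropylsilyl)-5α-labd-8(17)-en-14-yn-19,20-olide (C9 epimers) | O[C@@H]1CC(=C)C(O)(CC[C@@](O)(C#C[Si](C(C)C)(C(C)C)C(C)C)CO[Si](C(C)C)(C(C)C)C(C)C)[C@]23CCC[C@](C)(C(=O)OC2)[C@H]13 | intermediate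
35 | (13R)-9α,13-epoxy-6β-hydroxy-16-(triisopropylsilyloxy)-15-(triisopropylsilyl)-5α-labd-8(17)-en-14-yn-19,20-olide | O[C@@H]1CC(=C)[C@]2(CC[C@](CO[Si](C(C)C)(C(C)C)C(C)C)(C#C[Si](C(C)C)(C(C)C)C(C)C)O2)[C@]23CCC[C@](C)(C(=O)OC2)[C@H]13 | intermediate
36 | (13R)-8β,17:9α,13-diepoxy-6β-hydroxy-16-(triisopropylsilyloxy)-15-(triisopropylsilyl)-5α-labd-14-yn-19,20-olide | O[C@@H]1C[C@@]2(CO2)[C@]2(CC[C@](CO[Si](C(C)C)(C(C)C)C(C)C)(C#C[Si](C(C)C)(C(C)C)C(C)C)O2)[C@]23CCC[C@](C)(C(=O)OC2)[C@H]13 | intermediate
37 | (13R)-6β-acetoxy-8β,17:9α,13-diepoxy-16-(triisopropylsilyloxy)-15-(triisopropylsilyl)-5α-labd-14-yn-19,20-olide | CC(=O)O[C@@H]1C[C@@]2(CO2)[C@]2(CC[C@](CO[Si](C(C)C)(C(C)C)C(C)C)(C#C[Si](C(C)C)(C(C)C)C(C)C)O2)[C@]23CCC[C@](C)(C(=O)OC2)[C@H]13 | intermediate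
38 | (13R)-6β-acetoxy-8β,17:9α,13-diepoxy-16-hydroxy-5α-labd-14-yn-19,20-olide | CC(=O)O[C@@H]1C[C@@]2(CO2)[C@]2(CC[C@](CO)(C#C)O2)[C@]23CCC[C@](C)(C(=O)OC2)[C@H]13 | intermediate
39 | (13R)-6β-acetoxy-8β,17:9α,13:15,16-triepoxy-5α-labd-14-en-19,20-olide (CNP0173713.2; 4S,5R,6R,8R,9S,10S,13R) | CC(=O)O[C@@H]1C[C@@]2(CO2)[C@]2(CC[C@]3(C=COC3)O2)[C@]23CCC[C@](C)(C(=O)OC2)[C@H]13 | target

**Summary and risks**

Total step count: 25 (9 to the dienone, 8 for the side chain, 8 after the union). Longest linear sequence: 17 steps (steps 1–9 and 18–25).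

Steps most likely to fail:

- **Step 21.** The C9 allyl cation may be captured with too little facial bias, may lose a proton from C11 to give a diene, or the free 6β-hydroxyl may attack the lactone. The fallback sets out from 34 and rejoins at 37, so steps 21 to 23 are bypassed. The secondary 6β-hydroxyl would first be acetylated (Ac2O, DMAP) to the 6β-acetate F4. A Babler–Dauben oxidative transposition with pyridinium chlorochromate, (C5H5NH)[CrO3Cl], would turn the tertiary allylic alcohol of either C9 epimer into the single 8(9)-en-17-al F5. Luche reduction (NaBH4, CeCl3·7H2O) would give the allylic alcohol F6. Sharpless asymmetric epoxidation (Ti(Oi-Pr)4, D-(−)-diethyl tartrate, t-BuOOH) would place oxygen on the β face and give the 8β,9β-epoxy alcohol F7. Catalytic camphorsulfonic acid would let the C13 hydroxyl open the epoxide at C9, 5-exo and with inversion, to the 9α,13-epoxy-8β,17-diol F8. Tosylation of the primary hydroxyl (TsCl, pyridine) to the 17-tosylate F9 and treatment with NaH would close the 8β,17-epoxide, which is 37. C8 and C9 are then both set by a reagent-controlled epoxidation and two stereospecific displacements.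

- **Step 6.** The ion pair may discriminate the enolate faces poorly, or hydroxide may open the lactone before C-alkylation. The fallback sets out from 10 and rejoins at 12. The lithium enolate (LiN(SiMe3)2, THF, −78 °C) would be allylated with allyl acetate in a Tsuji–Trost asymmetric allylic alkylation, using [Pd(C3H5)Cl]2 and the appropriate enantiomer of trans-N,N'-bis(2-diphenylphosphinobenzoyl)cyclohexane-1,2-diamine, to give (S)-4-allyl-8-isopropoxy-5-methoxy-4,7-dimethylisochroman-3-one F1. Hydroboration with 9-borabicyclo[3.3.1]nonane and oxidation with NaBO3 would give the (S)-4-(3-hydroxypropyl) lactone F2. Chlorination with PPh3 and CCl4 would return 12.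

- **Step 19.** The extended dienolate may form incompletely, the ketone may reconjugate during the quench, or protonation may return to C17. The fallback sets out from 31 and rejoins at 33. Silylation under thermodynamic control (Me3SiCl, NaI, Et3N, MeCN) would fix the extended isomer as the tris(trimethylsilyl) dienol ether F3, in which the two tertiary hydroxyls are also silylated. Fluoride-triggered release of the dienolate in the presence of acetic acid (Bu4N[Ph3SiF2], AcOH, THF, −78 °C) would give kinetic protonation at C7, and the tertiary trimethylsilyl ethers would fall off on mildly acidic work-up to give 33.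

**Further compounds**

F1 | step 6 | (S)-4-allyl-8-isopropoxy-5-methoxy-4,7-dimethylisochroman-3-one | Cc1cc(OC)c2c(c1OC(C)C)COC(=O)[C@@]2(C)CC=C
F2 | step 6 | (S)-4-(3-hydroxypropyl)-8-isopropoxy-5-methoxy-4,7-dimethylisochroman-3-one | Cc1cc(OC)c2c(c1OC(C)C)COC(=O)[C@@]2(C)CCCO
F3 | step 19 | 6,9,13-tris(trimethylsilyloxy)-6,8(17)-dien-14-yne dienol ether of 31 (C9 epimers) | C[Si](C)(C)OC1=CC(=C)C(O[Si](C)(C)C)(CC[C@@](O[Si](C)(C)C)(C#C[Si](C(C)C)(C(C)C)C(C)C)CO[Si](C(C)C)(C(C)C)C(C)C)[C@]23CCC[C@](C)(C(=O)OC2)[C@H]13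
F4 | step 21 | 6β-acetate of 34 (C9 epimers) | CC(=O)O[C@@H]1CC(=C)C(O)(CC[C@@](O)(C#C[Si](C(C)C)(C(C)C)C(C)C)CO[Si](C(C)C)(C(C)C)C(C)C)[C@]23CCC[C@](C)(C(=O)OC2)[C@H]13
F5 | step 21 | (13R)-6β-acetoxy-13-hydroxy-17-oxo-16-(triisopropylsilyloxy)-15-(triisopropylsilyl)-5α-labd-8(9)-en-14-yn-19,20-olide | CC(=O)O[C@@H]1CC(C=O)=C(CC[C@@](O)(C#C[Si](C(C)C)(C(C)C)C(C)C)CO[Si](C(C)C)(C(C)C)C(C)C)[C@]23CCC[C@](C)(C(=O)OC2)[C@H]13
F6 | step 21 | (13R)-6β-acetoxy-13,17-dihydroxy-16-(triisopropylsilyloxy)-15-(triisopropylsilyl)-5α-labd-8(9)-en-14-yn-19,20-olide | CC(=O)O[C@@H]1CC(CO)=C(CC[C@@](O)(C#C[Si](C(C)C)(C(C)C)C(C)C)CO[Si](C(C)C)(C(C)C)C(C)C)[C@]23CCC[C@](C)(C(=O)OC2)[C@H]13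
F7 | step 21 | (13R)-6β-acetoxy-8β,9β-epoxy-13,17-dihydroxy-16-(triisopropylsilyloxy)-15-(triisopropylsilyl)-5α-labd-14-yn-19,20-olide | CC(=O)O[C@@H]1C[C@]2(CO)O[C@]2(CC[C@@](O)(C#C[Si](C(C)C)(C(C)C)C(C)C)CO[Si](C(C)C)(C(C)C)C(C)C)[C@]23CCC[C@](C)(C(=O)OC2)[C@H]13
F8 | step 21 | (13R)-6β-acetoxy-9α,13-epoxy-8β,17-dihydroxy-16-(triisopropylsilyloxy)-15-(triisopropylsilyl)-5α-labd-14-yn-19,20-olide | CC(=O)O[C@@H]1C[C@@](O)(CO)[C@]2(CC[C@](CO[Si](C(C)C)(C(C)C)C(C)C)(C#C[Si](C(C)C)(C(C)C)C(C)C)O2)[C@]23CCC[C@](C)(C(=O)OC2)[C@H]13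
F9 | step 21 | 17-(4-methylbenzenesulfonate) of F8 | CC(=O)O[C@@H]1C[C@@](O)(COS(=O)(=O)c4ccc(C)cc4)[C@]2(CC[C@](CO[Si](C(C)C)(C(C)C)C(C)C)(C#C[Si](C(C)C)(C(C)C)C(C)C)O2)[C@]23CCC[C@](C)(C(=O)OC2)[C@H]13
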